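**Retrosynthetic overview**
1. Maltepolide D ⇒ (final desilylation, late C5 oxidation) 20-membered macrolactone, opened at C7–C8: intramolecular Stille coupling of a (Z)-vinyl iodide with an (E)-vinylstannane closes the macrocycle, the last ring formed.
2. Seco compound ⇒ C2=C3 by Still–Gennari olefination of a north aldehyde (C3–C7, Evans syn-aldol) with the C19 phosphonopropionate ester of the C8–C24 core.
3. Core ⇒ C11 by allenylborane propargylation of a (Z)-enal (C12=C13 from a first Still–Gennari reaction); C19–C20 by Nozaki–Hiyama–Kishi addition of a lactate-derived C20–C24 vinyl iodide.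
4. Oxolane (first ring formed) ⇒ 5-exo epoxide opening with inversion at C14 of a triol built from 2-deoxy-D-ribose (C13–C17) by Brown anti-crotylation (C17, C18).

Assumption: locants C1–C24 used in names and explanations follow the macrolide skeleton (C1 lactone carbonyl, C14–C17 oxolane carbons, C19 lactone carbinol, C24 side-chain methyl).

**Side-chain fragment (C20–C24)**

Step 1
Reactants: 1 ethyl (S)-lactate
Product: 2 (S)-2-hydroxy-N-methoxy-N-methylpropanamide
Conditions: MeNHOMe·HCl, i-PrMgCl, THF, −20 to 0 °C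
Reagents that add atoms: N,O-dimethylhydroxylamine hydrochloride, CNOC.Cl
Why: Weinreb amide formation by aminolysis of the ester with the magnesium amide; the lactate stereocentre (future C23) is not touched.

Step 2
Reactants: 2 (S)-2-hydroxy-N-methoxy-N-methylpropanamide
Product: 3 (S)-2-(tert-butyldimethylsilyloxy)-N-methoxy-N-methylpropanamide
Conditions: TBSCl, imidazole, DMF, rt
Reagents that add atoms: tert-butyldimethylsilyl chloride, CC(C)(C)[Si](C)(C)Cl
Why: Standard silylation of a secondary alcohol.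

Step 3
Reactants: 3 (S)-2-(tert-butyldimethylsilyloxy)-N-methoxy-N-methylpropanamide; 4 ethynyltrimethylsilane
Product: 5 (S)-4-(tert-butyldimethylsilyloxy)-1-(trimethylsilyl)pent-1-yn-3-one
Conditions: 4, n-BuLi, THF, −78 °C; then 3, −78 to 0 °C
Reagents that add atoms: none
Why: Weinreb ketone synthesis; the chelated tetrahedral intermediate prevents over-addition and the acetylide does not epimerise the α-silyloxy centre.

Step 4
Reactants: 5 (S)-4-(tert-butyldimethylsilyloxy)-1-(trimethylsilyl)pent-1-yn-3-one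
Product: 6 (3R,4S)-4-(tert-butyldimethylsilyloxy)-1-(trimethylsilyl)pent-1-yn-3-ol
Conditions: RuCl[(S,S)-TsDPEN](p-cymene) (2 mol %), i-PrOH, rt
Reagents that add atoms: none
Why: Noyori asymmetric transfer hydrogenation of an ynone; the (S,S) catalyst places the alkynyl group in the aryl-type position and gives the 3R carbinol (C22), anti to the C23 oxygen, under catalyst control.

Step 5
Reactants: 6 (3R,4S)-4-(tert-butyldimethylsilyloxy)-1-(trimethylsilyl)pent-1-yn-3-ol
Product: 7 (3R,4S)-3,4-bis(tert-butyldimethylsilyloxy)-1-(trimethylsilyl)pent-1-yne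
Conditions: TBSOTf, 2,6-lutidine, CH2Cl2, 0 °C
Reagents that add atoms: tert-butyldimethylsilyl triflate, CC(C)(C)[Si](C)(C)OS(=O)(=O)C(F)(F)F
Why: Silylation of the propargylic alcohol with the reactive triflate.

Step 6
Reactants: 7 (3R,4S)-3,4-bis(tert-butyldimethylsilyloxy)-1-(trimethylsilyl)pent-1-yne
Product: 8 (3R,4S)-3,4-bis(tert-butyldimethylsilyloxy)pent-1-yne
Conditions: K2CO3, MeOH, rt
Reagents that add atoms: none
Why: Methanolysis of the alkynyl C–Si bond; the O-silyl ethers are stable to these conditions.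

Step 7
Reactants: 8 (3R,4S)-3,4-bis(tert-butyldimethylsilyloxy)pent-1-yne
Product: 10 (1E,3R,4S)-3,4-bis(tert-butyldimethylsilyloxy)-1-iodopent-1-ene, via alkenylzirconocene chloride 9 (not isolated)
Conditions: Cp2Zr(H)Cl, THF, rt; then I2, 0 °C
Reagents that add atoms: iodine, II
Why: Schwartz hydrozirconation adds Zr–H syn with zirconium at the terminal carbon, and iodinolysis with retention gives the (E)-vinyl iodide.

**North fragment (C3–C7)**

Step 8
Reactants: 11 prop-2-yn-1-ol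
Product: 13 (E)-3-iodo-2-methylprop-2-en-1-ol, via vinylalane 12 (not isolated)
Conditions: Me3Al, Cp2ZrCl2 (25 mol %), CH2Cl2, 0 °C to rt; then I2, THF, −30 to 0 °C
Reagents that add atoms: trimethylaluminium, C[Al](C)C; iodine, II
Why: Negishi zirconium-catalysed carboalumination adds methyl and aluminium syn across the alkyne (methyl at the internal carbon), and iodinolysis with retention fixes the E geometry of the future C6=C7 bond.

Step 9
Reactants: 13 (E)-3-iodo-2-methylprop-2-en-1-ol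
Product: 14 (E)-3-iodo-2-methylprop-2-enal
Conditions: MnO2, CH2Cl2, rt (solution used directly)
Reagents that add atoms: none
Why: Mild allylic oxidation that does not isomerise the alkene.

Step 10
Reactants: 15 (4R)-4-benzyl-3-propanoyl-1,3-oxazolidin-2-one; 14 (E)-3-iodo-2-methylprop-2-enal
Product: 16 (4R)-4-benzyl-3-[(2R,3R,4E)-3-hydroxy-5-iodo-2,4-dimethylpent-4-enoyl]-1,3-oxazolidin-2-one
Conditions: 15, Bu2BOTf, Et3N, CH2Cl2, −78 to 0 °C; then 14, −78 to 0 °C; pH 7 buffer, MeOH, H2O2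
Reagents that add atoms: none
Why: Evans syn-aldol through the (Z)-boron enolate and a Zimmerman–Traxler chair; the (R)-auxiliary sets the α-methyl centre (C4 of the target) and the syn carbinol (C5, later oxidised).

Step 11
Reactants: 16 (4R)-4-benzyl-3-[(2R,3R,4E)-3-hydroxy-5-iodo-2,4-dimethylpent-4-enoyl]-1,3-oxazolidin-2-one
Product: 17 (2R,3R,4E)-3-hydroxy-5-iodo-N-methoxy-N,2,4-trimethylpent-4-enamide
Conditions: MeNHOMe·HCl, Me3Al, CH2Cl2, −20 to 0 °C
Reagents that add atoms: N,O-dimethylhydroxylamine hydrochloride, CNOC.Cl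
Why: Aluminium amide transamination of the imide, assisted by the free β-hydroxyl, releases the auxiliary without epimerisation.

Step 12
Reactants: 17 (2R,3R,4E)-3-hydroxy-5-iodo-N-methoxy-N,2,4-trimethylpent-4-enamide
Product: 18 (2R,3R,4E)-5-iodo-N-methoxy-N,2,4-trimethyl-3-(triethylsilyloxy)pent-4-enamide
Conditions: TESOTf, 2,6-lutidine, CH2Cl2, −78 °C
Reagents that add atoms: triethylsilyl triflate, CC[Si](CC)(CC)OS(=O)(=O)C(F)(F)F
Why: The C5 hydroxyl is masked as a TES ether, which can later be removed in the presence of TBS ethers.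

Step 13
Reactants: 18 (2R,3R,4E)-5-iodo-N-methoxy-N,2,4-trimethyl-3-(triethylsilyloxy)pent-4-enamide
Product: 19 (2R,3R,4E)-N-methoxy-N,2,4-trimethyl-3-(triethylsilyloxy)-5-(trimethylstannyl)pent-4-enamide
Conditions: (Me3Sn)2, Pd(PPh3)4 (5 mol %), toluene, 80 °C
Reagents that add atoms: hexamethylditin, C[Sn](C)(C)[Sn](C)(C)C
Why: Palladium-catalysed stannylation (oxidative addition of zerovalent palladium to the C–I bond, transmetalation with the ditin) replaces iodine by tin with retention of the E geometry.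

Step 14
Reactants: 19 (2R,3R,4E)-N-methoxy-N,2,4-trimethyl-3-(triethylsilyloxy)-5-(trimethylstannyl)pent-4-enamide
Product: 20 (2R,3R,4E)-2,4-dimethyl-3-(triethylsilyloxy)-5-(trimethylstannyl)pent-4-enal
Conditions: i-Bu2AlH (DIBAL-H), THF, −78 °C; Rochelle salt work-up
Reagents that add atoms: none
Why: Weinreb amide reduction stops at the aldehyde through the stable chelated aluminium hemiaminal; the α-centre is not epimerised at low temperature.

**Phosphono acid**

Step 15
Reactants: 21 methyl 2-[bis(2,2,2-trifluoroethoxy)phosphoryl]propanoate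
Product: 22 2-[bis(2,2,2-trifluoroethoxy)phosphoryl]propanoic acid
Conditions: Me3SnOH, 1,2-dichloroethane, 70 °C; then dilute aq. HCl
Reagents that add atoms: trimethyltin hydroxide, C[Sn](C)(C)O
Why: Neutral tin hydroxide cleavage of the methyl carboxylate spares the base-labile trifluoroethyl phosphonate esters.

**Oxolane core and endgame (longest linear sequence)**

Step 16
Reactants: 23 2-deoxy-D-ribose
Product: 24 (2R,3S)-4-(1,3-dithian-2-yl)butane-1,2,3-triol
Conditions: HS(CH2)3SH, conc. HCl, 0 °C to rt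
Reagents that add atoms: propane-1,3-dithiol, SCCCS
Why: Acid-catalysed dithioacetalisation opens the lactol to the acyclic chain carrying the future C14 and C15 stereocentres.

Step 17
Reactants: 24 (2R,3S)-4-(1,3-dithian-2-yl)butane-1,2,3-triol
Product: 25 (1S)-2-(1,3-dithian-2-yl)-1-[(4R)-2,2-dimethyl-1,3-dioxolan-4-yl]ethan-1-ol
Conditions: 2,2-dimethoxypropane, p-TsOH (cat.), acetone, 0 °C
Reagents that add atoms: 2,2-dimethoxypropane, COC(C)(C)OC
Why: Acetalisation favours the terminal dioxolane over the cis-disubstituted internal one, leaving only the C15 hydroxyl free.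

Step 18
Reactants: 25 (1S)-2-(1,3-dithian-2-yl)-1-[(4R)-2,2-dimethyl-1,3-dioxolan-4-yl]ethan-1-ol
Product: 26 2-[(2S)-2-[(4R)-2,2-dimethyl-1,3-dioxolan-4-yl]-2-methoxyethyl]-1,3-dithiane
Conditions: NaH, MeI, THF, 0 °C
Reagents that add atoms: iodomethane, CI
Why: Williamson etherification installs the C15 methyl ether; the alkoxide is methylated much faster than sulfur at 0 °C.

Step 19
Reactants: 26 2-[(2S)-2-[(4R)-2,2-dimethyl-1,3-dioxolan-4-yl]-2-methoxyethyl]-1,3-dithiane
Product: 27 (3S)-3-[(4R)-2,2-dimethyl-1,3-dioxolan-4-yl]-3-methoxypropanal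
Conditions: I2, NaHCO3, acetone/H2O, 0 °C
Reagents that add atoms: water, O
Why: Buffered oxidative hydrolysis of the dithiane unmasks the C17 aldehyde without acid or base, so the acetonide and the eliminable β-methoxy group survive.

Step 20
Reactants: 27 (3S)-3-[(4R)-2,2-dimethyl-1,3-dioxolan-4-yl]-3-methoxypropanal
Product: 28 (1S,3R,4S)-1-[(4R)-2,2-dimethyl-1,3-dioxolan-4-yl]-1-methoxy-4-methylhex-5-en-3-ol
Conditions: trans-2-butene, n-BuLi, KOtBu, THF, −78 to −45 °C; (−)-Ipc2BOMe, −78 °C; BF3·OEt2; then 27, −78 °C; NaOH, H2O2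
Reagents that add atoms: trans-2-butene, C/C=C/C (transferred as its (E)-crotyl-B(Ipc)2 derivative)
Why: Brown crotylboration through a chair transition state; the (E)-crotyl geometry gives the 17,18-anti relationship and the Ipc groups from (+)-α-pinene direct attack to the Si face, setting C17 and C18 under reagent control.

Step 21
Reactants: 28 (1S,3R,4S)-1-[(4R)-2,2-dimethyl-1,3-dioxolan-4-yl]-1-methoxy-4-methylhex-5-en-3-ol
Product: 29 (2R,3S,5R,6S)-3-methoxy-6-methyloct-7-ene-1,2,5-triol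
Conditions: AcOH/H2O 4:1, 40 °C
Reagents that add atoms: none
Why: Mild acidic hydrolysis of the acetonide; the methyl ether and the homoallylic alcohol are inert.

Step 22
Reactants: 29 (2R,3S,5R,6S)-3-methoxy-6-methyloct-7-ene-1,2,5-triol
Product: 30 (2R,3S,5R,6S)-2,5-dihydroxy-3-methoxy-6-methyloct-7-en-1-yl 4-methylbenzenesulfonate
Conditions: TsCl, Bu2SnO (2 mol %), Et3N, CH2Cl2, 0 °C to rt
Reagents that add atoms: 4-methylbenzenesulfonyl chloride, Cc1ccc(cc1)S(Cl)(=O)=O
Why: Tin-acetal-catalysed sulfonylation activates only the primary hydroxyl of the terminal 1,2-diol.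

Step 23
Reactants: 30 (2R,3S,5R,6S)-2,5-dihydroxy-3-methoxy-6-methyloct-7-en-1-yl 4-methylbenzenesulfonate
Product: 32 [(2S,3S,5R)-5-[(2S)-but-3-en-2-yl]-3-methoxyoxolan-2-yl]methanol, via epoxy alcohol 31 (not isolated)
Conditions: K2CO3, MeOH, 0 °C to rt; then CSA (cat.), CH2Cl2, rt
Reagents that add atoms: none
Why: Base closes the terminal epoxide (C14 retained) and the C17 hydroxyl opens it in a 5-exo-tet SN2 reaction at C14 with inversion, giving the 2,5-trans-2,3-cis oxolane with the C14 and C15 configurations of the target.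

Step 24
Reactants: 32 [(2S,3S,5R)-5-[(2S)-but-3-en-2-yl]-3-methoxyoxolan-2-yl]methanol
Product: 33 (2R,3S,5R)-5-[(2S)-but-3-en-2-yl]-3-methoxyoxolane-2-carbaldehyde
Conditions: PhI(OAc)2, TEMPO (cat.), CH2Cl2, rt
Reagents that add atoms: none
Why: Oxoammonium oxidation of the primary alcohol under non-basic conditions avoids epimerisation of the α-alkoxy aldehyde.

Step 25
Reactants: 33 (2R,3S,5R)-5-[(2S)-but-3-en-2-yl]-3-methoxyoxolane-2-carbaldehyde; 21 methyl 2-[bis(2,2,2-trifluoroethoxy)phosphoryl]propanoate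
Product: 34 methyl (2Z)-3-[(2S,3S,5R)-5-[(2S)-but-3-en-2-yl]-3-methoxyoxolan-2-yl]-2-methylprop-2-enoate
Conditions: 21, KN(SiMe3)2 (KHMDS), 18-crown-6, THF, −78 °C; then 33
Reagents that add atoms: none
Why: Still–Gennari olefination; the electron-poor phosphonate eliminates under kinetic control and gives the (Z)-trisubstituted C12=C13 alkene.

Step 26
Reactants: 34 methyl (2Z)-3-[(2S,3S,5R)-5-[(2S)-but-3-en-2-yl]-3-methoxyoxolan-2-yl]-2-methylprop-2-enoate
Product: 35 methyl (2Z)-3-[(2S,3S,5R)-3-methoxy-5-[(2R)-1-oxopropan-2-yl]oxolan-2-yl]-2-methylprop-2-enoate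
Conditions: O3, CH2Cl2, −78 °C (Sudan Red 7B end point); then PPh3, −78 °C to rt
Reagents that add atoms: ozone, [O-][O+]=O
Why: Ozonolysis cleaves the electron-rich terminal alkene much faster than the electron-poor trisubstituted enoate, unmasking the C19 aldehyde under neutral conditions.

Step 27
Reactants: 35 methyl (2Z)-3-[(2S,3S,5R)-3-methoxy-5-[(2R)-1-oxopropan-2-yl]oxolan-2-yl]-2-methylprop-2-enoate; 10 (1E,3R,4S)-3,4-bis(tert-butyldimethylsilyloxy)-1-iodopent-1-ene
Product: 36 methyl (2Z)-3-[(2S,3S,5R)-5-[(2S,3R,4E,6R,7S)-6,7-bis(tert-butyldimethylsilyloxy)-3-hydroxyoct-4-en-2-yl]-3-methoxyoxolan-2-yl]-2-methylprop-2-enoate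
Conditions: CrCl2, NiCl2 (1 mol %), DMSO, rt
Reagents that add atoms: none
Why: Nozaki–Hiyama–Kishi coupling; the alkenylchromium species adds only to the aldehyde, with the E geometry retained, and Felkin–Anh control reinforced by 1,3-anti induction from the C17 oxygen favours the 19R alcohol (syn to the C18 methyl).

Step 28
Reactants: 36 (C19 alcohol above)
Product: 37 C19 triethylsilyl ether of 36
Conditions: TESOTf, 2,6-lutidine, CH2Cl2, −78 °C
Reagents that add atoms: triethylsilyl triflate, CC[Si](CC)(CC)OS(=O)(=O)C(F)(F)F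
Why: Temporary protection of the lactone carbinol that can be removed later without touching TBS ethers.

Step 29
Reactants: 37 C19 triethylsilyl ether of 36
Product: 38 (Z)-allylic alcohol (37 with C11 as CH2OH in place of CO2Me)
Conditions: i-Bu2AlH (DIBAL-H), CH2Cl2, −78 °C
Reagents that add atoms: none
Why: 1,2-Reduction of the enoate to the allylic alcohol; silyl ethers and the alkene geometry are unaffected.

Step 30
Reactants: 38 (Z)-allylic alcohol
Product: 39 (Z)-enal (C11 aldehyde)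
Conditions: PhI(OAc)2, TEMPO (cat.), CH2Cl2, rt
Reagents that add atoms: none
Why: Mild oxoammonium oxidation gives the α-methyl (Z)-enal without Z/E isomerisation; it is used at once.

Step 31
Reactants: 39 (Z)-enal
Product: 40 (11R)-homopropargylic alcohol (39 with C11 as CH(OH)CH2C≡CH)
Conditions: allenylmagnesium bromide, (+)-Ipc2BOMe, Et2O, −78 °C to rt; then 39, −78 °C; NaOH, H2O2
Reagents that add atoms: allenylmagnesium bromide, C=C=C[Mg]Br (transferred as B-allenyl-B(Ipc)2)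
Why: Asymmetric propargylation by SE2' allenylboration through a cyclic transition state; the reagent from (+)-Ipc2BOMe attacks the Re face of the enal, in the same sense as its allyl analogue, and sets 11R under reagent control.

Step 32
Reactants: 40 (11R)-homopropargylic alcohol
Product: 41 C11 tert-butyldimethylsilyl ether of 40
Conditions: TBSOTf, 2,6-lutidine, CH2Cl2, −78 to 0 °C
Reagents that add atoms: tert-butyldimethylsilyl triflate, CC(C)(C)[Si](C)(C)OS(=O)(=O)C(F)(F)F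
Why: Silylation of the hindered allylic alcohol with the reactive triflate.

Step 33
Reactants: 41 C11 TBS ether
Product: 42 1-iodoalkyne (41 with C8–I)
Conditions: NIS, AgNO3 (10 mol %), acetone, rt, dark
Reagents that add atoms: N-iodosuccinimide, O=C1CCC(=O)N1I
Why: Silver-catalysed electrophilic iodination of the terminal alkyne C–H; alkenes and silyl ethers are not attacked.

Step 34
Reactants: 42 1-iodoalkyne
Product: 43 (8Z)-vinyl iodide
Conditions: 2-nitrobenzenesulfonylhydrazide, Et3N, THF/i-PrOH, rt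
Reagents that add atoms: none
Why: Diimide generated in the flask adds H2 syn to the iodoalkyne and gives the (Z)-vinyl iodide; the hindered internal alkenes react far more slowly.

Step 35
Reactants: 43 (8Z)-vinyl iodide
Product: 44 C19 alcohol (43 without the triethylsilyl group)
Conditions: HF·pyridine, pyridine, THF, 0 °C
Reagents that add atoms: none
Why: Buffered fluoride removes the TES ether much faster than the three TBS ethers.

Step 36
Reactants: 44 C19 alcohol; 22 2-[bis(2,2,2-trifluoroethoxy)phosphoryl]propanoic acid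
Product: 45 C19 2-[bis(2,2,2-trifluoroethoxy)phosphoryl]propanoate of 44 (both epimers at the phosphonate carbon)
Conditions: DCC, DMAP (cat.), CH2Cl2, 0 °C to rt
Reagents that add atoms: none
Why: Steglich esterification of the hindered allylic alcohol with a small acid that has no alkene geometry to lose; C19 is not touched.

Step 37
Reactants: 45 C19 phosphonopropionate; 20 (2R,3R,4E)-2,4-dimethyl-3-(triethylsilyloxy)-5-(trimethylstannyl)pent-4-enal
Product: 46 seco ester: C19 (2Z,4S,5R,6E)-2,4,6-trimethyl-5-(triethylsilyloxy)-7-(trimethylstannyl)hepta-2,6-dienoate of 44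
Conditions: 45, KN(SiMe3)2 (KHMDS), 18-crown-6, THF, −78 °C; then 20
Reagents that add atoms: none
Why: Still–Gennari olefination forms the 2Z trisubstituted enoate after the ester bond already exists, so neither the Z geometry nor C4 is exposed to acyl activation.

Step 38
Reactants: 46 seco ester
Product: 47 macrolactone (49 with C5 as (5R)-CH(OSiEt3) in place of C=O)
Conditions: Pd2(dba)3 (20 mol %), AsPh3, i-Pr2NEt, DMF, 1 mM, 40 °C
Reagents that add atoms: none
Why: Intramolecular Stille coupling under high dilution closes the 20-membered ring at C7–C8 with retention of both alkene geometries (6E,8Z-diene); zerovalent palladium inserts into the vinyl C–I bond much faster than it ionises the allylic ester.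

Step 39
Reactants: 47 macrolactone
Product: 48 (5R)-C5 alcohol (47 without the triethylsilyl group)
Conditions: HF·pyridine, pyridine, THF, 0 °C
Reagents that add atoms: none
Why: Selective cleavage of the TES ether in the presence of three TBS ethers; buffered fluoride avoids ionising the dienylic C5–O bond.

Step 40
Reactants: 48 (5R)-C5 alcohol
Product: 49 11,22,23-tris-O-(tert-butyldimethylsilyl)maltepolide D
Conditions: Dess–Martin periodinane, NaHCO3, CH2Cl2, 0 °C to rt
Reagents that add atoms: none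
Why: Buffered, non-basic Dess–Martin oxidation forms the C5 ketone without epimerising the now doubly activated C4 centre or isomerising the 8Z alkene.

Step 41
Reactants: 49 11,22,23-tris-O-(tert-butyldimethylsilyl)maltepolide D
Product: 50 maltepolide D
Conditions: HF·pyridine, pyridine, THF, 0 °C to rt
Reagents that add atoms: none
Why: Global desilylation under mildly acidic buffered conditions that leave the C4 centre, the lactone and the dienone intact.

**Compound list**
1 | ethyl (S)-lactate | CCOC(=O)[C@H](C)O | starting material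
2 | (S)-2-hydroxy-N-methoxy-N-methylpropanamide | CON(C)C(=O)[C@H](C)O | intermediate
3 | (S)-2-(tert-butyldimethylsilyloxy)-N-methoxy-N-methylpropanamide | CON(C)C(=O)[C@H](C)O[Si](C)(C)C(C)(C)C | intermediate
4 | ethynyltrimethylsilane | C#C[Si](C)(C)C | starting material
5 | (S)-4-(tert-butyldimethylsilyloxy)-1-(trimethylsilyl)pent-1-yn-3-one | C[C@H](O[Si](C)(C)C(C)(C)C)C(=O)C#C[Si](C)(C)C | intermediate
6 | (3R,4S)-4-(tert-butyldimethylsilyloxy)-1-(trimethylsilyl)pent-1-yn-3-ol | C[C@H](O[Si](C)(C)C(C)(C)C)[C@H](O)C#C[Si](C)(C)C | intermediate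
7 | (3R,4S)-3,4-bis(tert-butyldimethylsilyloxy)-1-(trimethylsilyl)pent-1-yne | C[C@H](O[Si](C)(C)C(C)(C)C)[C@H](O[Si](C)(C)C(C)(C)C)C#C[Si](C)(C)C | intermediate
8 | (3R,4S)-3,4-bis(tert-butyldimethylsilyloxy)pent-1-yne | C[C@H](O[Si](C)(C)C(C)(C)C)[C@H](O[Si](C)(C)C(C)(C)C)C#C | intermediate
9 | chlorido[(1E,3R,4S)-3,4-bis(tert-butyldimethylsilyloxy)pent-1-en-1-yl]bis(cyclopentadienyl)zirconium | C[C@H](O[Si](C)(C)C(C)(C)C)[C@H](O[Si](C)(C)C(C)(C)C)/C=C/[Zr](Cl)(C1C=CC=C1)C1C=CC=C1 | intermediate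
10 | (1E,3R,4S)-3,4-bis(tert-butyldimethylsilyloxy)-1-iodopent-1-ene | C[C@H](O[Si](C)(C)C(C)(C)C)[C@H](O[Si](C)(C)C(C)(C)C)/C=C/I | intermediate
11 | prop-2-yn-1-ol | C#CCO | starting material
12 | dimethylaluminium alkoxide of (E)-3-(dimethylalumanyl)-2-methylprop-2-en-1-ol | C[Al](C)/C=C(\C)CO[Al](C)C | intermediate
13 | (E)-3-iodo-2-methylprop-2-en-1-ol | OC/C(C)=C/I | intermediate
14 | (E)-3-iodo-2-methylprop-2-enal | O=C/C(C)=C/I | intermediate
15 | (4R)-4-benzyl-3-propanoyl-1,3-oxazolidin-2-one | CCC(=O)N1[C@H](Cc2ccccc2)COC1=O | starting material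
16 | (4R)-4-benzyl-3-[(2R,3R,4E)-3-hydroxy-5-iodo-2,4-dimethylpent-4-enoyl]-1,3-oxazolidin-2-one | O=C1OC[C@@H](Cc2ccccc2)N1C(=O)[C@H](C)[C@@H](O)/C(C)=C/I | intermediate
17 | (2R,3R,4E)-3-hydroxy-5-iodo-N-methoxy-N,2,4-trimethylpent-4-enamide | CON(C)C(=O)[C@H](C)[C@@H](O)/C(C)=C/I | intermediate
18 | (2R,3R,4E)-5-iodo-N-methoxy-N,2,4-trimethyl-3-(triethylsilyloxy)pent-4-enamide | CON(C)C(=O)[C@H](C)[C@@H](O[Si](CC)(CC)CC)/C(C)=C/I | intermediate
19 | (2R,3R,4E)-N-methoxy-N,2,4-trimethyl-3-(triethylsilyloxy)-5-(trimethylstannyl)pent-4-enamide | CON(C)C(=O)[C@H](C)[C@@H](O[Si](CC)(CC)CC)/C(C)=C/[Sn](C)(C)C | intermediate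
20 | (2R,3R,4E)-2,4-dimethyl-3-(triethylsilyloxy)-5-(trimethylstannyl)pent-4-enal | O=C[C@H](C)[C@@H](O[Si](CC)(CC)CC)/C(C)=C/[Sn](C)(C)C | intermediate
21 | methyl 2-[bis(2,2,2-trifluoroethoxy)phosphoryl]propanoate | COC(=O)C(C)P(=O)(OCC(F)(F)F)OCC(F)(F)F | starting material
22 | 2-[bis(2,2,2-trifluoroethoxy)phosphoryl]propanoic acid | OC(=O)C(C)P(=O)(OCC(F)(F)F)OCC(F)(F)F | intermediate
23 | 2-deoxy-D-ribose (pyranose form) | OC1C[C@H](O)[C@H](O)CO1 | starting material
24 | (2R,3S)-4-(1,3-dithian-2-yl)butane-1,2,3-triol | C1CSC(SC1)C[C@H](O)[C@H](O)CO | intermediate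
25 | (1S)-2-(1,3-dithian-2-yl)-1-[(4R)-2,2-dimethyl-1,3-dioxolan-4-yl]ethan-1-ol | C1CSC(SC1)C[C@H](O)[C@H]1COC(C)(C)O1 | intermediate
26 | 2-[(2S)-2-[(4R)-2,2-dimethyl-1,3-dioxolan-4-yl]-2-methoxyethyl]-1,3-dithiane | C1CSC(SC1)C[C@H](OC)[C@H]1COC(C)(C)O1 | intermediate
27 | (3S)-3-[(4R)-2,2-dimethyl-1,3-dioxolan-4-yl]-3-methoxypropanal | O=CC[C@H](OC)[C@H]1COC(C)(C)O1 | intermediate
28 | (1S,3R,4S)-1-[(4R)-2,2-dimethyl-1,3-dioxolan-4-yl]-1-methoxy-4-methylhex-5-en-3-ol | C=C[C@H](C)[C@H](O)C[C@H](OC)[C@H]1COC(C)(C)O1 | intermediate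
29 | (2R,3S,5R,6S)-3-methoxy-6-methyloct-7-ene-1,2,5-triol | C=C[C@H](C)[C@H](O)C[C@H](OC)[C@H](O)CO | intermediate
30 | (2R,3S,5R,6S)-2,5-dihydroxy-3-methoxy-6-methyloct-7-en-1-yl 4-methylbenzenesulfonate | C=C[C@H](C)[C@H](O)C[C@H](OC)[C@H](O)COS(=O)(=O)c1ccc(C)cc1 | intermediate
31 | (3S,4R,6S)-6-methoxy-3-methyl-6-[(2R)-oxiran-2-yl]hex-1-en-4-ol | C=C[C@H](C)[C@H](O)C[C@H](OC)[C@H]1CO1 | intermediate
32 | [(2S,3S,5R)-5-[(2S)-but-3-en-2-yl]-3-methoxyoxolan-2-yl]methanol | CO[C@H]1C[C@@H](O[C@H]1CO)[C@@H](C)C=C | intermediate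
33 | (2R,3S,5R)-5-[(2S)-but-3-en-2-yl]-3-methoxyoxolane-2-carbaldehyde | CO[C@H]1C[C@@H](O[C@H]1C=O)[C@@H](C)C=C | intermediate
34 | methyl (2Z)-3-[(2S,3S,5R)-5-[(2S)-but-3-en-2-yl]-3-methoxyoxolan-2-yl]-2-methylprop-2-enoate | CO[C@H]1C[C@@H](O[C@H]1/C=C(/C)C(=O)OC)[C@@H](C)C=C | intermediate
35 | methyl (2Z)-3-[(2S,3S,5R)-3-methoxy-5-[(2R)-1-oxopropan-2-yl]oxolan-2-yl]-2-methylprop-2-enoate | CO[C@H]1C[C@@H](O[C@H]1/C=C(/C)C(=O)OC)[C@@H](C)C=O | intermediate
36 | methyl (2Z)-3-[(2S,3S,5R)-5-[(2S,3R,4E,6R,7S)-6,7-bis(tert-butyldimethylsilyloxy)-3-hydroxyoct-4-en-2-yl]-3-methoxyoxolan-2-yl]-2-methylprop-2-enoate | CO[C@H]1C[C@@H](O[C@H]1/C=C(/C)C(=O)OC)[C@@H](C)[C@H](O)/C=C/[C@@H](O[Si](C)(C)C(C)(C)C)[C@H](C)O[Si](C)(C)C(C)(C)C | intermediate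
37 | C19 triethylsilyl ether of 36 | CO[C@H]1C[C@@H](O[C@H]1/C=C(/C)C(=O)OC)[C@@H](C)[C@H](O[Si](CC)(CC)CC)/C=C/[C@@H](O[Si](C)(C)C(C)(C)C)[C@H](C)O[Si](C)(C)C(C)(C)C | intermediate
38 | (Z)-allylic alcohol: 37 with C11 as CH2OH | CO[C@H]1C[C@@H](O[C@H]1/C=C(/C)CO)[C@@H](C)[C@H](O[Si](CC)(CC)CC)/C=C/[C@@H](O[Si](C)(C)C(C)(C)C)[C@H](C)O[Si](C)(C)C(C)(C)C | intermediate
39 | (Z)-enal: 38 with C11 as CHO | CO[C@H]1C[C@@H](O[C@H]1/C=C(/C)C=O)[C@@H](C)[C@H](O[Si](CC)(CC)CC)/C=C/[C@@H](O[Si](C)(C)C(C)(C)C)[C@H](C)O[Si](C)(C)C(C)(C)C | intermediate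
40 | (11R)-homopropargylic alcohol: 39 with C11 as CH(OH)CH2C≡CH | CO[C@H]1C[C@@H](O[C@H]1/C=C(/C)[C@H](O)CC#C)[C@@H](C)[C@H](O[Si](CC)(CC)CC)/C=C/[C@@H](O[Si](C)(C)C(C)(C)C)[C@H](C)O[Si](C)(C)C(C)(C)C | intermediate
41 | C11 tert-butyldimethylsilyl ether of 40 | CO[C@H]1C[C@@H](O[C@H]1/C=C(/C)[C@H](O[Si](C)(C)C(C)(C)C)CC#C)[C@@H](C)[C@H](O[Si](CC)(CC)CC)/C=C/[C@@H](O[Si](C)(C)C(C)(C)C)[C@H](C)O[Si](C)(C)C(C)(C)C | intermediate
42 | 1-iodoalkyne: 41 with I on C8 | CO[C@H]1C[C@@H](O[C@H]1/C=C(/C)[C@H](O[Si](C)(C)C(C)(C)C)CC#CI)[C@@H](C)[C@H](O[Si](CC)(CC)CC)/C=C/[C@@H](O[Si](C)(C)C(C)(C)C)[C@H](C)O[Si](C)(C)C(C)(C)C | intermediate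
43 | (8Z)-vinyl iodide from 42 | CO[C@H]1C[C@@H](O[C@H]1/C=C(/C)[C@H](O[Si](C)(C)C(C)(C)C)C/C=C\I)[C@@H](C)[C@H](O[Si](CC)(CC)CC)/C=C/[C@@H](O[Si](C)(C)C(C)(C)C)[C@H](C)O[Si](C)(C)C(C)(C)C | intermediate
44 | C19 alcohol: 43 without the triethylsilyl group | CO[C@H]1C[C@@H](O[C@H]1/C=C(/C)[C@H](O[Si](C)(C)C(C)(C)C)C/C=C\I)[C@@H](C)[C@H](O)/C=C/[C@@H](O[Si](C)(C)C(C)(C)C)[C@H](C)O[Si](C)(C)C(C)(C)C | intermediate
45 | C19 2-[bis(2,2,2-trifluoroethoxy)phosphoryl]propanoate of 44 | CO[C@H]1C[C@@H](O[C@H]1/C=C(/C)[C@H](O[Si](C)(C)C(C)(C)C)C/C=C\I)[C@@H](C)[C@H](OC(=O)C(C)P(=O)(OCC(F)(F)F)OCC(F)(F)F)/C=C/[C@@H](O[Si](C)(C)C(C)(C)C)[C@H](C)O[Si](C)(C)C(C)(C)C | intermediate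
46 | seco ester: C19 (2Z,4S,5R,6E)-2,4,6-trimethyl-5-(triethylsilyloxy)-7-(trimethylstannyl)hepta-2,6-dienoate of 44 | CO[C@H]1C[C@@H](O[C@H]1/C=C(/C)[C@H](O[Si](C)(C)C(C)(C)C)C/C=C\I)[C@@H](C)[C@H](OC(=O)/C(C)=C\[C@H](C)[C@@H](O[Si](CC)(CC)CC)/C(C)=C/[Sn](C)(C)C)/C=C/[C@@H](O[Si](C)(C)C(C)(C)C)[C@H](C)O[Si](C)(C)C(C)(C)C | intermediate
47 | macrolactone: 49 with C5 as (5R)-CH(OSiEt3) | CO[C@H]1C[C@H]2O[C@H]1/C=C(/C)[C@H](O[Si](C)(C)C(C)(C)C)C/C=C\C=C(/C)[C@H](O[Si](CC)(CC)CC)[C@@H](C)/C=C(/C)C(=O)O[C@H](/C=C/[C@@H](O[Si](C)(C)C(C)(C)C)[C@H](C)O[Si](C)(C)C(C)(C)C)[C@@H]2C | intermediate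
48 | (5R)-C5 alcohol: 47 without the triethylsilyl group | CO[C@H]1C[C@H]2O[C@H]1/C=C(/C)[C@H](O[Si](C)(C)C(C)(C)C)C/C=C\C=C(/C)[C@H](O)[C@@H](C)/C=C(/C)C(=O)O[C@H](/C=C/[C@@H](O[Si](C)(C)C(C)(C)C)[C@H](C)O[Si](C)(C)C(C)(C)C)[C@@H]2C | intermediate
49 | 11,22,23-tris-O-(tert-butyldimethylsilyl)maltepolide D | CO[C@H]1C[C@H]2O[C@H]1/C=C(/C)[C@H](O[Si](C)(C)C(C)(C)C)C/C=C\C=C(/C)C(=O)[C@@H](C)/C=C(/C)C(=O)O[C@H](/C=C/[C@@H](O[Si](C)(C)C(C)(C)C)[C@H](C)O[Si](C)(C)C(C)(C)C)[C@@H]2C | intermediate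
50 | maltepolide D | CO[C@H]1C[C@H]2O[C@H]1/C=C(/C)[C@H](O)C/C=C\C=C(/C)C(=O)[C@@H](C)/C=C(/C)C(=O)O[C@H](/C=C/[C@@H](O)[C@H](C)O)[C@@H]2C | target

**Step count and risks**

Total step count: 41 (side chain 7, north fragment 7, phosphono acid 1, core and endgame 26).
Longest linear sequence: 26 steps (steps 16–41, from 2-deoxy-D-ribose 23 to 50), 63 % of the total.

Steps most likely to fail:

Step 27 (Nozaki–Hiyama–Kishi addition, C19 configuration). Felkin selectivity of alkenylchromium additions to α-methyl aldehydes can be modest. The fallback sets out from 36 obtained as a C19 epimer mixture and comes back at 36 as a single isomer. The mixture is oxidised with Dess–Martin periodinane and NaHCO3 to the C19 enone F1, and the ketone is then reduced under reagent control with (R)-2-methyl-CBS-oxazaborolidine and catecholborane in toluene at −78 °C, the alkenyl group acting as the large substituent, to give the 19R alcohol.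

Step 37 (Still–Gennari union of two large fragments). The hindered phosphonate ester 45 may react sluggishly or with eroded Z selectivity. The fallback sets out from 20 and 21 and comes back at 46. Aldehyde 20 is olefinated with the small reagent 21 (KN(SiMe3)2, 18-crown-6, THF, −78 °C) to the (Z)-methyl enoate F2. The methyl ester is cleaved with Me3SnOH to the (Z)-acid F3, and F3 is esterified with alcohol 44 under Yamaguchi conditions (2,4,6-trichlorobenzoyl chloride, Et3N, then 44 and DMAP, toluene, rt).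

Step 38 (Stille macrocyclisation). Oligomerisation, destannylation or ionisation of the allylic ester may compete with closure of the 20-membered ring. The fallback sets out from 45 and 20 and comes back at 47, moving the ring closure to C2=C3. The two fragments are joined first by an intermolecular Stille coupling (Pd2(dba)3, AsPh3, DMF, rt) to the open-chain dienyl aldehyde phosphonate F4, and the ring is then closed by an intramolecular Still–Gennari olefination (KN(SiMe3)2, 18-crown-6, THF, 1 mM, −78 °C).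

Further compounds
F1 | step 27 | C19 enone: 36 with C19 as C=O | CO[C@H]1C[C@@H](O[C@H]1/C=C(/C)C(=O)OC)[C@@H](C)C(=O)/C=C/[C@@H](O[Si](C)(C)C(C)(C)C)[C@H](C)O[Si](C)(C)C(C)(C)C
F2 | step 37 | methyl (2Z,4S,5R,6E)-2,4,6-trimethyl-5-(triethylsilyloxy)-7-(trimethylstannyl)hepta-2,6-dienoate | COC(=O)/C(C)=C\[C@H](C)[C@@H](O[Si](CC)(CC)CC)/C(C)=C/[Sn](C)(C)C
F3 | step 37 | (2Z,4S,5R,6E)-2,4,6-trimethyl-5-(triethylsilyloxy)-7-(trimethylstannyl)hepta-2,6-dienoic acid | OC(=O)/C(C)=C\[C@H](C)[C@@H](O[Si](CC)(CC)CC)/C(C)=C/[Sn](C)(C)C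
F4 | step 38 | open-chain (6E,8Z)-dienyl C3 aldehyde carrying the C19 phosphonopropionate (45 with I replaced by the C3–C7 unit of 20) | CO[C@H]1C[C@@H](O[C@H]1/C=C(/C)[C@H](O[Si](C)(C)C(C)(C)C)C/C=C\C=C(/C)[C@H](O[Si](CC)(CC)CC)[C@@H](C)C=O)[C@@H](C)[C@H](OC(=O)C(C)P(=O)(OCC(F)(F)F)OCC(F)(F)F)/C=C/[C@@H](O[Si](C)(C)C(C)(C)C)[C@H](C)O[Si](C)(C)C(C)(C)C
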